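**Plan**

- Retrosynthesis: the aldehyde is traced back to a methyl group, and the three ring bromines to one ring CH and two carboxyl groups, which leads to 2,3-dihydroxy-5-methylterephthalic acid. The ring is then cut at C3–C4 and C5–C6 (target numbering) into diethyl oxalate and diethyl 3-methyladipate.
- Enabling feature: the hydroxyl-bearing C4/C5 are the two carbons of an oxalate. The bromine-bearing C3 and C6 are the ester-activated α-carbons of an adipate; each carboxyl there sits ortho to a hydroxyl and can later be displaced ipso by bromine. C1 and C2 are the adipate's C3 and C4.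
- Forward: esterification, double Claisen condensation that closes the only ring, aromatisation, saponification, tribromination with double decarboxylation, acetylation, benzylic dibromination, hydrolysis.
- Stereochemistry: the target is achiral. The single stereocentre of the adipate is carried as a racemate and erased on aromatisation.

Key step: step 2

Remark: commercial racemic 3-methyladipic acid is assumed, and compound 6 is written as its bis-enol tautomer.

**Route**

Step 1
Reactants: 1 3-methyladipic acid (racemic); 2 ethanol
Product: 3 diethyl 3-methyladipate (racemic)
Conditions: EtOH (excess), H2SO4 (cat.), reflux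
Reagents that add atoms: ethanol (2), CCO
Why: Fischer esterification driven to completion by the excess alcohol; the remote methyl-bearing stereocentre is not touched.

Step 2
Reactants: 3 diethyl 3-methyladipate; 4 diethyl oxalate
Product: 6 diethyl 2,3-dihydroxy-5-methylcyclohexa-1,3-diene-1,4-dicarboxylate (racemic bis-enol of the 2,3-dioxo diester), via diethyl 2-(2-ethoxy-2-oxoacetyl)-4-methylhexanedioate 5 (not isolated)
Conditions: NaOEt (2.5 equiv), 4 (1.3 equiv), Et2O, slow addition of 3, 0 °C → reflux; then cold 2 M HCl
Reagents that add atoms: none
Why: An ethoxide-generated ester enolate of 3 acylates one carbonyl of the non-enolisable oxalate 4 (crossed Claisen condensation) to give 5 as its stabilised enolate, and the second α-carbon then attacks the remaining oxalyl ester with loss of ethoxide to form the second C–C bond. The closest known reaction type is the double Claisen condensation of adipic esters with oxalic esters to 2,3-dioxocyclohexane-1,4-dicarboxylates. The single ring closes in a 6-exo-trig, Dieckmann-type mode. No new stereocentre results, because both newly substituted α-carbons are planar in the bis-enol and the methyl-bearing carbon remains racemic. The step needs chemoselectivity for intermolecular oxalylation over 5-exo Dieckmann closure of 3 to a cyclopentanone; this is secured by the more electrophilic α-dicarbonyl ester held in excess, by the reversibility of all acylations under ethoxide, and by the doubly deprotonated, chelated bis-enolate of 6 as thermodynamic sink. Within 5 the enolate deactivates its own ketone and conjugated ester, so the terminal oxalyl ester is the only good electrophile for the second closure.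

Step 3
Reactants: 6 diethyl 2,3-dihydroxy-5-methylcyclohexa-1,3-diene-1,4-dicarboxylate; 7 bromine
Product: 9 diethyl 2,3-dihydroxy-5-methylterephthalate, via diethyl 1-bromo-3-hydroxy-5-methyl-2-oxocyclohex-3-ene-1,4-dicarboxylate 8 (not isolated)
Conditions: Br2 (1.0 equiv), CHCl3, 0 °C; then pyridine (2.5 equiv), reflux
Reagents that add atoms: none
Why: Halogenation–dehydrohalogenation aromatisation: the enol is brominated at its ester-bearing carbon to give 8, base-mediated E2 loss of HBr follows, and the resulting dienone tautomerises to the catechol; any over-bromination could only reach the ring CH that is to carry bromine later.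

Step 4
Reactants: 9 diethyl 2,3-dihydroxy-5-methylterephthalate
Product: 10 2,3-dihydroxy-5-methylterephthalic acid
Conditions: KOH (8 equiv), H2O/EtOH (1:1), reflux, N2; then conc. HCl to pH 1
Reagents that add atoms: potassium hydroxide, [K+].[OH-]
Why: Saponification of both salicylate-type esters by excess hydroxide, the ester between the hydroxyl and the methyl group setting the forcing conditions; the inert atmosphere keeps the catecholate from autoxidation.

Step 5
Reactants: 10 2,3-dihydroxy-5-methylterephthalic acid; 7 bromine
Product: 13 3,4,6-tribromo-5-methylbenzene-1,2-diol, via 5-bromo-2,3-dihydroxy-6-methylterephthalic acid 11 (not isolated), via 4,6-dibromo-2,3-dihydroxy-5-methylbenzoic acid 12 (not isolated)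
Conditions: Br2 (3.2 equiv), AcOH/H2O (4:1), 20 → 60 °C; aq. NaHSO3 work-up
Reagents that add atoms: bromine (7), BrBr
Why: Electrophilic bromination first at the only ring CH (para to a hydroxyl), then ipso at each carboxyl-bearing carbon, which lies ortho to a hydroxyl, with loss of CO2 from the bromodienone (bromodecarboxylation of ortho-hydroxybenzoic acids, as in salicylic acid to tribromophenol); the bisulfite work-up should return any ortho-quinone or bromodienone to the catechol.

Step 6
Reactants: 13 3,4,6-tribromo-5-methylbenzene-1,2-diol
Product: 14 3,4,6-tribromo-5-methyl-1,2-phenylene diacetate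
Conditions: Ac2O (3 equiv), pyridine, DMAP (cat.), 20 °C
Reagents that add atoms: acetic anhydride, CC(=O)OC(C)=O
Why: DMAP-catalysed O-acetylation masks both phenols, which would otherwise quench the radical chain and be oxidised by NBS in the next step.

Step 7
Reactants: 14 3,4,6-tribromo-5-methyl-1,2-phenylene diacetate
Product: 15 3,4,6-tribromo-5-(dibromomethyl)-1,2-phenylene diacetate
Conditions: NBS (2.5 equiv), AIBN (cat.), PhCF3, reflux, hν
Reagents that add atoms: N-bromosuccinimide, O=C1CCC(=O)N1Br
Why: Wohl–Ziegler radical bromination; with every ring position substituted and the acetate methyls unreactive, the benzylic methyl is the only site for hydrogen abstraction, and excess NBS should take it to the gem-dibromide as is known for 2,6-dihalotoluenes.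

Step 8
Reactants: 15 3,4,6-tribromo-5-(dibromomethyl)-1,2-phenylene diacetate
Product: 17 2,3,6-tribromo-4,5-dihydroxybenzaldehyde, via 3,4,6-tribromo-5-(dibromomethyl)benzene-1,2-diol 16 (not isolated)
Conditions: 3 M H2SO4 (aq.)/1,4-dioxane (1:2), 95 °C
Reagents that add atoms: water, O
Why: Acid-catalysed ester hydrolysis frees the catechol 16, whose hydroxyl para to the dibromomethyl group assists ionisation of a C–Br bond so that water converts the gem-dibromide into the aldehyde (benzal halide hydrolysis), under non-oxidising and non-basic conditions that spare the catechol.

**Compound list**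

1 | 3-methyladipic acid (3-methylhexanedioic acid, racemic) | CC(CCC(=O)O)CC(=O)O | starting material
2 | ethanol | CCO | starting material
3 | diethyl 3-methyladipate (racemic) | CCOC(=O)CC(C)CCC(=O)OCC | intermediate
4 | diethyl oxalate | CCOC(=O)C(=O)OCC | starting material
5 | diethyl 2-(2-ethoxy-2-oxoacetyl)-4-methylhexanedioate (racemic diastereomer mixture, present as its sodium enolate, not isolated) | CCOC(=O)CC(C)CC(C(=O)OCC)C(=O)C(=O)OCC | intermediate
6 | diethyl 2,3-dihydroxy-5-methylcyclohexa-1,3-diene-1,4-dicarboxylate (racemic, bis-enol of the 2,3-dioxo diester) | CCOC(=O)C1=C(O)C(O)=C(C(=O)OCC)C(C)C1 | intermediate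
7 | bromine | BrBr | starting material
8 | diethyl 1-bromo-3-hydroxy-5-methyl-2-oxocyclohex-3-ene-1,4-dicarboxylate (racemic diastereomer mixture, not isolated) | CCOC(=O)C1(Br)CC(C)C(C(=O)OCC)=C(O)C1=O | intermediate
9 | diethyl 2,3-dihydroxy-5-methylterephthalate | CCOC(=O)c1cc(C)c(C(=O)OCC)c(O)c1O | intermediate
10 | 2,3-dihydroxy-5-methylterephthalic acid | Cc1cc(C(=O)O)c(O)c(O)c1C(=O)O | intermediate
11 | 5-bromo-2,3-dihydroxy-6-methylterephthalic acid (not isolated) | Cc1c(Br)c(C(=O)O)c(O)c(O)c1C(=O)O | intermediate
12 | 4,6-dibromo-2,3-dihydroxy-5-methylbenzoic acid (not isolated) | Cc1c(Br)c(C(=O)O)c(O)c(O)c1Br | intermediate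
13 | 3,4,6-tribromo-5-methylbenzene-1,2-diol | Cc1c(Br)c(Br)c(O)c(O)c1Br | intermediate
14 | 3,4,6-tribromo-5-methyl-1,2-phenylene diacetate | Cc1c(Br)c(Br)c(OC(C)=O)c(OC(C)=O)c1Br | intermediate
15 | 3,4,6-tribromo-5-(dibromomethyl)-1,2-phenylene diacetate | BrC(Br)c1c(Br)c(Br)c(OC(C)=O)c(OC(C)=O)c1Br | intermediate
16 | 3,4,6-tribromo-5-(dibromomethyl)benzene-1,2-diol (not isolated) | BrC(Br)c1c(Br)c(Br)c(O)c(O)c1Br | intermediate
17 | 2,3,6-tribromo-4,5-dihydroxybenzaldehyde | O=Cc1c(Br)c(O)c(O)c(Br)c1Br | target

**Step count and risks**

Total step count: 8. Longest linear sequence: 8 steps (from 1 to 17).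

Steps most likely to fail:

Step 2. The adipate may close on itself (Dieckmann) to a cyclopentanone β-keto ester, or the second acylation at the β-branched α-carbon may stay incomplete, so that open-chain material accumulates. The fallback replaces the equilibrating alkoxide condensation with an irreversible, base-free double C-acylation. Setting out from 3, internal-quench silylation (LiN(iPr)2, Me3SiCl, THF, −78 °C) would give the bis(silyl ketene acetal) 1,6-diethoxy-3-methyl-1,6-bis(trimethylsilyloxy)hexa-1,5-diene F1. Treatment of this with oxalyl chloride (Me3SiOTf cat., CH2Cl2, −78 → 20 °C) should form the same two bonds and return to the route at 6.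

Step 5. Ipso substitution may stall at a bromo acid because the ring is deactivated, or the catechol may be consumed by over-oxidation to an ortho-quinone that the reductive work-up does not fully return. The fallback separates decarboxylation from bromination. Setting out from 10, thermal protodecarboxylation (Cu2O cat., quinoline, 200 °C) would give 4-methylbenzene-1,2-diol F2. Exhaustive bromination of its three free ring positions (Br2, 3 equiv, AcOH, 20 °C) should then rejoin the route at 13.

Step 7. The second hydrogen abstraction may be retarded by the two ortho bromines, so that the bromination stops at the benzylic monobromide. The fallback works at the monohalide oxidation level. Setting out from 14, NBS (1.05 equiv, AIBN cat., PhCF3, reflux) would give 3,4,6-tribromo-5-(bromomethyl)-1,2-phenylene diacetate F3. A Kornblum-type oxidation with N-methylmorpholine N-oxide (MeCN, 20 → 60 °C) would convert this into 3,4,6-tribromo-5-formyl-1,2-phenylene diacetate F4. Acidic hydrolysis of the acetates (3 M H2SO4/1,4-dioxane, 80 °C) then comes back to the route at 17.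

Further compounds
F1 | step 2 | 1,6-diethoxy-3-methyl-1,6-bis(trimethylsilyloxy)hexa-1,5-diene (racemic, mixture of double-bond isomers) | CCOC(O[Si](C)(C)C)=CC(C)CC=C(OCC)O[Si](C)(C)C
F2 | step 5 | 4-methylbenzene-1,2-diol | Cc1ccc(O)c(O)c1
F3 | step 7 | 3,4,6-tribromo-5-(bromomethyl)-1,2-phenylene diacetate | BrCc1c(Br)c(Br)c(OC(C)=O)c(OC(C)=O)c1Br
F4 | step 7 | 3,4,6-tribromo-5-formyl-1,2-phenylene diacetate | O=Cc1c(Br)c(Br)c(OC(C)=O)c(OC(C)=O)c1Br
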